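## Structural features

Neonambiquinone A (17) is a para-terphenyl. A central 1,4-benzoquinone (ring B, carbonyl carbons C1 and C4) carries two 4-hydroxyphenyl rings, ring A on C3 and ring C on C6, each joined through one aryl–quinone C–C bond. C2 bears an acetoxy group and C5 only hydrogen, so just one of the two aryl-free positions of ring B is oxygenated and the ring has no symmetry. There is no stereocentre and no stereogenic double bond, so no neighbouring stereocentres need to be related. The one stereocentre met on the way (the carbinol carbon of 7, 10 and 11, the future C1) is carried racemic and disappears on aromatisation. The fragile group is the C2 acetate: as an enol ester of a quinone it is a vinylogous anhydride that aqueous base, alcohols, amines, thiols and hydride donors cleave or attack. The quinone is also reducible and open to conjugate addition at C5, and the free phenols are oxidisable. The real difficulty is therefore the placing of functionality. C2 must be oxygenated and C5 must not, and of three acidic hydroxyl functions only the least nucleophilic one, whose ester is the most labile, must be acetylated. The key step exploits the run C2(OAc)–C3(aryl)–C4(C=O)–C5(H) of ring B. An ester oxygen next to an aryl-bearing carbon, followed by a carbonyl carbon bonded only to ring atoms, is the imprint of two events: a propargylic acetate shifting to the neighbouring alkyne carbon, and CO being captured between the old alkyne terminus and a terminal methylene.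

## Logic of the disconnections

**17 ⇒ 16.**
- Bonds cut: the O–H bonds of the two outer phenols are exchanged for O–CO2tBu bonds.
- Reason: free phenols would not survive the oxidation of ring B, and a tert-butyl carbonate is one of the few phenol masks that falls to anhydrous acid alone.
- Gain: 16 has no free hydroxyl group, so nothing competes with or attacks the C2 acetate.
- Demand: the forward step must work without water, base, nucleophile or reductant and should leave only volatile by-products.

**16 ⇒ 15.**
- Bonds cut: the C1=O bond is cut (C1 returns to C–H) and C4=O is taken back to C4–OH.
- Reason: C1 lies para to C4, so a C4 phenol with hydrogen on C1 already fixes the place of the second carbonyl group.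
- Gain: a labile quinone enol ester becomes an ordinary aryl acetate on a benzene ring.
- Demand: the oxidation must go para (C1) and not ortho (C5), must be nearly neutral, and must find no other phenol in the molecule.

**15 ⇒ 11 + 12.**
- Bonds cut: the ring bonds C3–C4 and C4–C5 are cut, which releases C4 as 12, and the ester oxygen is moved back from C2 to C1.
- Reason: this is the strategic cut. Ring B vanishes, and an open chain C3≡C2–C1–C6=C5 remains that already bears both aryl groups.
- Gain: acetylation of one particular oxygen, the hardest selectivity problem, becomes esterification of the only alcohol of an acyclic compound.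
- Demand: the forward step must move the acetate by a 1,2- and not a 1,3-shift, capture 12 at C3, and close C4 onto C5.

**11 ⇒ 10.**
- Bonds cut: the acyl–oxygen bond at C1.
- Reason: an ester that is both allylic and propargylic ionises easily and should exist for as few steps as possible.
- Gain: 10 is a stable alcohol that can be purified and stored.
- Demand: a mild acylation that leaves the carbonates alone.

**10 ⇒ 7 + 9.**
- Bonds cut: the bond between the alkyne terminus C3 and ring A.
- Reason: an sp–sp2 bond is among the most dependable C–C bonds to form, and the cut divides the molecule into two halves of similar size, each with one aryl ring.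
- Gain: both halves are simple monoaryl compounds.
- Demand: a weak, non-nucleophilic base at room temperature, and the free alcohol as coupling partner so that zerovalent palladium never meets an ionisable ester.

**9 ⇒ 8 + 2.**
- Bonds cut: the O–C(=O) bond of the carbonate.
- Reason and gain: this leads directly to two purchasable compounds.
- Demand: phenoxide formation under mild base only.

**7 ⇒ 5 + 6.**
- Bonds cut: the C1–C2 bond between carbinol and alkyne.
- Reason: carbonyl addition is the shortest way to a propargylic alcohol, and a racemic centre is acceptable.
- Gain: the two-carbon unit C2–C3 comes from a purchasable reagent.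
- Demand: 1,2-addition to the aldehyde must win over 1,4-addition and over attack on the carbonate, which calls for low temperature and a cold quench.

**5 ⇒ 4.**
- Bonds cut: the C6=C5 double bond, so that C5 becomes a one-carbon electrophile.
- Reason: C6 is benzylic and alpha to an aldehyde and is therefore easily functionalised.
- Gain: the branched enal is reduced to a linear aldehyde.
- Demand: only small amounts of secondary amine may be present, because such amines cleave aryl carbonates.

**4 ⇒ 3.**
- Bonds cut: none. The aldehyde carbon (future C1) is taken back to a primary alcohol, which is a change of oxidation level only.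
- Reason and gain: 3 is stable, whereas 4 is not.
- Demand: a neutral, non-aqueous oxidation that stops at the aldehyde.

**3 ⇒ 1 + 2.**
- Bonds cut: the carbonate O–C(=O) bond.
- Reason and gain: 1 contains ring C, C6 and C1 in the right connectivity.
- Demand: the phenol must react in the presence of the primary alcohol.

## Other disconnections considered

**Alternative 1:**
- **Cut.** The cut runs through C3–C4 and C6–C1. It divides ring B into two identical three-carbon pieces, each a molecule of methyl 3-(4-benzyloxyphenyl)-2-oxopropanoate A1.
- **Forward key step.** KOtBu would enolise A1 at the benzylic carbon. Each enolate would acylate on the ester carbon of the other molecule, with loss of two molecules of methanol, closing the ring as atromentin dibenzyl ether A2.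
- **In its favour.** All six ring carbons, both aryl groups and the quinone oxidation level come from one building block in one operation. No transition metal or pressurised gas is needed, and the step resembles the biosynthesis. On these points it is better than the chosen plan.
- **Against it: structure.** A2 is symmetric and has hydroxyl groups on both C2 and C5, whereas 17 has hydrogen on C5. One enolic C–O bond of a dihydroxyquinone would have to be removed reductively after a statistical desymmetrisation, and no dependable way to do this next to a reducible quinone is apparent.
- **Against it: mechanism.** The ketone carbonyl of A1 is more electrophilic than its ester carbonyl. Aldol addition and lactonisation should therefore compete with the double Claisen path, which nature enforces with enzyme-bound thioesters.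
- **Against it: endgame.** Benzyl ethers would have to fall to hydrogenolysis or a strong Lewis acid. Hydrogenolysis passes through the hydroquinone, in which the acetate can migrate.
- **Step economy.** A2 might be reached in about four steps, fewer than the seven that lead to 11. The repair work after it (desymmetrisation, deoxygenation, acetylation, debenzylation, reoxidation) makes the whole longer. The chosen plan writes the C5–H/C2–OAc pattern directly.

**Alternative 2:**
- **Cut.** Bonds C4–C5 and C6–C1 are broken, which removes C5 and C6 as an alkyne. This leaves 3-(4-benzyloxyphenyl)-4-isopropoxycyclobut-3-ene-1,2-dione A4 (C1 to C4, derived from diisopropyl squarate A3 by aryl addition and acid-induced rearrangement) and 1-benzyloxy-4-ethynylbenzene A5.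
- **Forward key step.** CoCl(PPh3)3 would insert into the C1–C4 bond between the two carbonyl groups of A4 to give the maleoyl metallacycle CoCl(PPh3)2[C(O)C(OiPr)=C(Ar)C(O)] A6. A6 would take up A5 to form 3,6-bis(4-benzyloxyphenyl)-2-isopropoxy-1,4-benzoquinone A7.
- **In its favour.** The reaction class is established, which is better than the chosen key step. The quinone level arrives directly, so no phenol oxidation is needed, which is also better. The two fragments are of equal size and the linear sequence would be about six or seven steps, equal to or better than the chosen plan.
- **Against it: metal economy.** A full equivalent of cobalt and several of phosphine are consumed.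
- **Against it: regiocontrol.** The orientation in which the terminal alkyne enters decides whether the aryl group ends on C6 or on C5. That orientation rests only on the modest electronic difference between the two acyl–cobalt bonds. The chosen plan has no such ambiguity, since the C6 aryl group is fixed in the chain.
- **Against it: endgame.** The C2 oxygen arrives as an isopropyl ether, so strong-acid dealkylation and acetylation of the hydroxyquinone are added. That acetylation would be selective while the outer phenols remain masked, which is equal to the chosen plan. The benzyl ethers bring the same endgame problem as in alternative 1.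
- **Balance.** The total step count is about equal. The key step is safer, but regiocontrol, endgame and metal economy are weaker.

**Alternative 3:**
- **Cut.** The cut is C4–C5, combined retrosynthetically with re-forming of the C1–C4 bond. This contracts ring B to racemic 4-hydroxy-3-isopropoxy-2-[4-(methoxymethoxy)phenyl]-4-{1-[4-(methoxymethoxy)phenyl]vinyl}cyclobut-2-en-1-one A8, derived from A3 by two successive organolithium additions.
- **Forward key step.** Heating A8 would open the four-membered ring at C1–C4, the hydroxyl group rotating outward, to dienylketene A9. Ketene carbon C4 of A9 closes on the vinyl CH2 (C5), and tautomerisation would give 2,5-bis[4-(methoxymethoxy)phenyl]-3-isopropoxybenzene-1,4-diol A10.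
- **In its favour: mechanism.** It uses the same kind of ketene and the same 6π closure as step 8. It reaches the ketene by a purely thermal, well-established ring opening, without catalyst, CO pressure or a competing acyloxy shift. On mechanistic safety it is clearly better.
- **In its favour: regiochemistry.** The second organolithium should attack the more electrophilic carbonyl, the one next to the alkoxy-bearing carbon, which is what is needed. Positional certainty is equal to that of the chosen plan.
- **In its favour: oxidation.** The C1 oxygen is already present, so a mild hydroquinone oxidation replaces a para-selective phenol oxidation, which is better.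
- **Against it: reagents.** Two cryogenic organolithium steps dictate ether-type protecting groups, and the 1-arylvinyl nucleophile needs its own preparation.
- **Against it: endgame.** The C2 oxygen arrives as an isopropyl ether. The acid that cleaves it would also strip the methoxymethyl groups, leaving three free hydroxyls of which the least nucleophilic must be acetylated. That is exactly the problem the chosen plan avoids. If the methoxymethyl groups are kept until after acetylation, their removal needs protic acid in a nucleophilic medium, which endangers the acetate.
- **Step economy and balance.** About ten to eleven steps against ten, so equal or slightly worse. This is the more conservative ring synthesis. The chosen plan accepts a riskier ring-forming step in exchange for an acetate that is in place from the start and an endgame of two steps.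

Key step: step 8

Remark on the chemistry: the labels C1–C6 of the quinone ring are used for the same carbon atoms in all precursors, and compounds 7, 10 and 11 are racemates.

## Steps

Step 1
Reactants: 1 tyrosol [4-(2-hydroxyethyl)phenol]; 2 di-tert-butyl dicarbonate
Product: 3 tert-butyl 4-(2-hydroxyethyl)phenyl carbonate
Conditions: 2 (1.05 equiv), K2CO3 (1.5 equiv), acetone, rt
Reagents that add atoms: none
Why: Chemoselective O-tert-butoxycarbonylation: K2CO3 deprotonates only the phenol, and the phenoxide attacks 2 far faster than the neutral primary alcohol, which would need an acyl-transfer catalyst. The carbonate masks the phenol against later oxidations and turns the ring oxygen from a strong donor into a weak acceptor.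

Step 2
Reactants: 3 tert-butyl 4-(2-hydroxyethyl)phenyl carbonate
Product: 4 tert-butyl 4-(2-oxoethyl)phenyl carbonate
Conditions: Dess–Martin periodinane (1.2 equiv), CH2Cl2, 0 °C to rt
Reagents that add atoms: none
Why: The Dess–Martin oxidation stops at the aldehyde under nearly neutral, water-free conditions that the carbonate tolerates. Arylacetaldehyde 4 enolises and self-condenses readily, so after a short work-up it should be used on the same day without chromatography.

Step 3
Reactants: 4 tert-butyl 4-(2-oxoethyl)phenyl carbonate
Product: 5 tert-butyl 4-(3-oxoprop-1-en-2-yl)phenyl carbonate (the 2-arylacrolein)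
Conditions: 37 % aq. HCHO (1.2 equiv), pyrrolidine (10 mol %), EtCO2H (10 mol %), iPrOH, 45 °C
Reagents that add atoms: formaldehyde, SMILES C=O
Why: Organocatalytic alpha-methylenation (Mannich condensation followed by E1cB loss of the amine): the ammonium carboxylate turns formaldehyde into an iminium ion and 4 into its enamine, and the acidic benzylic alpha-proton makes the elimination fast. Only a tenth of an equivalent of largely protonated secondary amine is present, so aminolysis of the aryl carbonate should stay marginal; 5 is kept cold and used promptly because 2-arylacroleins oligomerise.

Step 4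
Reactants: 5 tert-butyl 4-(3-oxoprop-1-en-2-yl)phenyl carbonate; 6 ethynylmagnesium bromide
Product: 7 rac-tert-butyl 4-(3-hydroxypent-1-en-4-yn-2-yl)phenyl carbonate
Conditions: 6 (0.5 M in THF, 1.2 equiv), THF, −78 to −30 °C; sat. aq. NH4Cl added cold
Reagents that add atoms: none
Why: 1,2-Addition of an alkynyl Grignard reagent to an enal; at low temperature the aldehyde reacts much faster than the hindered tert-butyl carbonate, and cold protonation keeps the magnesium alkoxide from taking a carbonate group from a second molecule. The carbinol centre (future C1) forms as a racemate, which does not matter because it becomes an sp2 ring carbon in step 8.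

Step 5
Reactants: 8 4-iodophenol; 2 di-tert-butyl dicarbonate
Product: 9 tert-butyl 4-iodophenyl carbonate
Conditions: 2 (1.05 equiv), K2CO3 (1.5 equiv), acetone, rt
Reagents that add atoms: none
Why: Standard O-tert-butoxycarbonylation of a phenoxide. The acyloxy-type substituent makes the later alkyne aryl group (ring A) slightly electron-poor, which step 8 needs.

Step 6
Reactants: 7 rac-tert-butyl 4-(3-hydroxypent-1-en-4-yn-2-yl)phenyl carbonate; 9 tert-butyl 4-iodophenyl carbonate
Product: 10 rac-1,4-bis[4-(tert-butoxycarbonyloxy)phenyl]pent-4-en-1-yn-3-ol
Conditions: PdCl2(PPh3)2 (2 mol %), CuI (4 mol %), Et3N (3 equiv), THF (degassed), rt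
Reagents that add atoms: none
Why: Sonogashira coupling of a terminal alkyne with an aryl iodide proceeds at room temperature, where Heck reaction of the 1,1-disubstituted alkene cannot compete, and Et3N is too poor a nucleophile to touch the carbonates. Coupling the free alcohol rather than its ester means that no allylic-propargylic leaving group is offered to zerovalent palladium.

Step 7
Reactants: 10 rac-1,4-bis[4-(tert-butoxycarbonyloxy)phenyl]pent-4-en-1-yn-3-ol
Product: 11 rac-1,4-bis[4-(tert-butoxycarbonyloxy)phenyl]pent-4-en-1-yn-3-yl acetate
Conditions: Ac2O (1.5 equiv), pyridine (3 equiv), DMAP (5 mol %), CH2Cl2, 0 °C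
Reagents that add atoms: acetic anhydride, SMILES CC(=O)OC(C)=O
Why: DMAP-catalysed acetylation of the only free hydroxyl group in the molecule, so no selectivity question arises. These two carbons and two oxygens are the acetate of the target, installed where it is trivial to do so.

Step 8
Reactants: 11 rac-1,4-bis[4-(tert-butoxycarbonyloxy)phenyl]pent-4-en-1-yn-3-yl acetate; 12 carbon monoxide
Product: 15 3-acetoxy-2,5-bis[4-(tert-butoxycarbonyloxy)phenyl]phenol, via dienylketene 13 (not isolated), via cyclohexa-2,4-dienone 14 (not isolated)
Conditions: [RhCl(CO)2]2 (5 mol %), CO (10 bar), ClCH2CH2Cl (0.05 M), 80 °C, autoclave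
Reagents that add atoms: none
Why: Proposed new method: monovalent rhodium binds the alkyne of 11, the acetate carbonyl oxygen attacks C2 in a 5-exo fashion and the C1–O bond of the dioxolenium ring then breaks, so that the ester ends on C2 and a rhodium-bound vinylcarbene stands on C3 (1,2-acyloxy shift). Capture of 12 at the carbene carbon makes the C3–C4 bond and gives dienylketene 13, which can cyclise only from the geometry with C3 and C6 cis on the C2=C1 double bond. The one new ring closes by a thermal disrotatory 6π electrocyclisation that joins ketene carbon C4 to the methylene carbon C5 (CO insertion into a rhodacyclohexadiene followed by reductive elimination is the metal-bound equivalent), and dienone 14 tautomerises irreversibly to phenol 15. The closest known reaction type is the rhodium-catalysed [5+1] carbonylation of 3-acyloxy-1,4-enynes to resorcinol monoesters; an aryl group on the alkyne terminus has not been shown for it, which is why this step goes beyond known chemistry. No stereocentre is created, and the racemic carbinol centre C1 is flattened to an aromatic CH. The selectivity required is 1,2- over 1,3-acyloxy shift, since attack of the ester at the benzylic alkyne carbon C3 would lead away into allene chemistry and five-membered-ring carbonylation. Three features of 11 favour the 1,2-path: the carbonate on ring A is an acyloxy-type group with a slightly positive para substituent constant and so removes the cation stabilisation that draws the ester to C3, both shifts are reversible whereas aromatisation of 14 is not, and the 1-arylvinyl unit already sits next to C1 ready for ring closure. CO pressure above atmospheric should shorten the lifetime of the carbene and favour its capture, and the acetate can reach only C2 because it is delivered intramolecularly.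

Step 9
Reactants: 15 3-acetoxy-2,5-bis[4-(tert-butoxycarbonyloxy)phenyl]phenol
Product: 16 2-acetoxy-3,6-bis[4-(tert-butoxycarbonyloxy)phenyl]-1,4-benzoquinone
Conditions: (KSO3)2NO (2.5 equiv), aq. KH2PO4 (pH 6), nBu4NHSO4 (10 mol %), CH2Cl2–H2O, rt
Reagents that add atoms: potassium nitrosodisulfonate, SMILES [K+].[K+].[O]N(S(=O)(=O)[O-])S(=O)(=O)[O-]
Why: Teuber oxidation: one equivalent of the nitroxyl radical removes the phenolic hydrogen, a second couples through its oxygen at the hydrogen-bearing para carbon C1, and loss of imidodisulfonate gives the para-quinone, as is usual for phenols with a free para position even when it is flanked by two substituents. The outer rings are carbonates and not phenols and stay inert, and the two-phase medium at pH 6 keeps 16 in the organic layer, away from hydrolysis.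

Step 10
Reactants: 16 2-acetoxy-3,6-bis[4-(tert-butoxycarbonyloxy)phenyl]-1,4-benzoquinone
Product: 17 Neonambiquinone A [2-acetoxy-3,6-bis(4-hydroxyphenyl)-1,4-benzoquinone]
Conditions: CF3CO2H–CH2Cl2 (1:4, dry), 0 °C to rt; evaporation with toluene
Reagents that add atoms: none
Why: Acidolysis of tert-butyl carbonates (loss of the tert-butyl cation as the alkene, then decarboxylation) needs neither nucleophile nor base, so the vinylogous-anhydride acetate on C2 and the quinone are left alone. All by-products are volatile, so 17 can be isolated by evaporation and crystallisation without aqueous or basic work-up.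

## Compound list

1 | tyrosol, 4-(2-hydroxyethyl)phenol | OCCc1ccc(O)cc1 | starting material
2 | di-tert-butyl dicarbonate | CC(C)(C)OC(=O)OC(=O)OC(C)(C)C | starting material
3 | tert-butyl 4-(2-hydroxyethyl)phenyl carbonate | OCCc1ccc(OC(=O)OC(C)(C)C)cc1 | intermediate
4 | tert-butyl 4-(2-oxoethyl)phenyl carbonate | O=CCc1ccc(OC(=O)OC(C)(C)C)cc1 | intermediate
5 | tert-butyl 4-(3-oxoprop-1-en-2-yl)phenyl carbonate | C=C(C=O)c1ccc(OC(=O)OC(C)(C)C)cc1 | intermediate
6 | ethynylmagnesium bromide | C#C[Mg]Br | starting material
7 | rac-tert-butyl 4-(3-hydroxypent-1-en-4-yn-2-yl)phenyl carbonate | C#CC(O)C(=C)c1ccc(OC(=O)OC(C)(C)C)cc1 | intermediate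
8 | 4-iodophenol | Oc1ccc(I)cc1 | starting material
9 | tert-butyl 4-iodophenyl carbonate | CC(C)(C)OC(=O)Oc1ccc(I)cc1 | intermediate
10 | rac-1,4-bis[4-(tert-butoxycarbonyloxy)phenyl]pent-4-en-1-yn-3-ol | OC(C#Cc1ccc(OC(=O)OC(C)(C)C)cc1)C(=C)c1ccc(OC(=O)OC(C)(C)C)cc1 | intermediate
11 | rac-1,4-bis[4-(tert-butoxycarbonyloxy)phenyl]pent-4-en-1-yn-3-yl acetate | CC(=O)OC(C#Cc1ccc(OC(=O)OC(C)(C)C)cc1)C(=C)c1ccc(OC(=O)OC(C)(C)C)cc1 | intermediate
12 | carbon monoxide | [C-]#[O+] | starting material
13 | (3E)-3-acetoxy-2,5-bis[4-(tert-butoxycarbonyloxy)phenyl]hexa-1,3,5-trien-1-one (dienylketene, not isolated) | O=C=C(c1ccc(OC(=O)OC(C)(C)C)cc1)/C(OC(C)=O)=C\C(=C)c1ccc(OC(=O)OC(C)(C)C)cc1 | intermediate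
14 | 3-acetoxy-2,5-bis[4-(tert-butoxycarbonyloxy)phenyl]cyclohexa-2,4-dien-1-one (not isolated) | O=C1CC(c2ccc(OC(=O)OC(C)(C)C)cc2)=CC(OC(C)=O)=C1c1ccc(OC(=O)OC(C)(C)C)cc1 | intermediate
15 | 3-acetoxy-2,5-bis[4-(tert-butoxycarbonyloxy)phenyl]phenol | CC(=O)Oc1cc(-c2ccc(OC(=O)OC(C)(C)C)cc2)cc(O)c1-c1ccc(OC(=O)OC(C)(C)C)cc1 | intermediate
16 | 2-acetoxy-3,6-bis[4-(tert-butoxycarbonyloxy)phenyl]-1,4-benzoquinone | CC(=O)OC1=C(c2ccc(OC(=O)OC(C)(C)C)cc2)C(=O)C=C(c2ccc(OC(=O)OC(C)(C)C)cc2)C1=O | intermediate
17 | Neonambiquinone A | CC(=O)OC1=C(c2ccc(O)cc2)C(=O)C=C(c2ccc(O)cc2)C1=O | target

## Step count and least certain steps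

Total step count: 10.
Longest linear sequence: 9 (steps 1–4 and 6–10). Step 5 is a one-step side branch.

**Step 8 (key step, the only step beyond known chemistry).**
- Main risk: the acetate may migrate by the 1,3-path, through 6-endo attack of the ester oxygen at the benzylic alkyne carbon C3, because an aryl group stabilises positive charge there. Carbonylative closure of a five-membered instead of a six-membered ring could follow. That closure is also irreversible, so reversibility of the two shifts alone does not rescue the reaction.
- Secondary risks: interception of the ketene by the phenol already formed, and suppression of alkyne binding by too much CO.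
- Fallback (known chemistry only): it sets out from 9 and comes back at 15. Palladium-catalysed stannylation of 9 with (nBu3Sn)2 (Pd(PPh3)4, toluene, 110 °C) should give tert-butyl 4-(tributylstannyl)phenyl carbonate F1. Purchased 5-bromobenzene-1,3-diol F2 is iodinated between its two hydroxyl groups (I2, NaHCO3, H2O, 0 °C), the usual site for 5-substituted resorcinols, to 5-bromo-2-iodobenzene-1,3-diol F3. A double Stille coupling of F3 with two equivalents of F1 (PdCl2(PPh3)2, CuI, DMF, 80 °C) follows. It is base-free, so no phenoxide arises that could shuffle the carbonates. It should give the symmetric 2,5-bis[4-(tert-butoxycarbonyloxy)phenyl]benzene-1,3-diol F4. The two hydroxyl groups of F4 are equivalent, so one equivalent of Ac2O in pyridine at low temperature leads to 15, with only the degree of acetylation to be controlled.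

**Step 9.**
- Main risk: hydrogen abstraction may be slow from a phenol that is deactivated by the acetoxy group and crowded by ring A. The long contact with the aqueous phase would then allow hydrolytic loss of the C2 acetate.
- Secondary risk: attack at the ortho carbon C5.
- Fallback: it sets out from 15 and comes back at 16. It gives up preserving the acetate during the oxidation. A two-electron oxidation with PhI(OCOCF3)2 in MeCN–H2O at 0 °C delivers water to the para carbon, and brief stirring with aq. NaHCO3 completes the ester cleavage to 2-hydroxy-3,6-bis[4-(tert-butoxycarbonyloxy)phenyl]-1,4-benzoquinone F5. The only free hydroxyl group of F5 is then re-acetylated (Ac2O, pyridine, 0 °C) to 16.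

**Step 10.**
- Main risk: Friedel–Crafts tert-butylation of the liberated phenol rings by the tert-butyl cation, and solvolysis of the acetate if moisture enters. The usual cation traps (thiols, silanes) cannot be used, because they would add to or reduce the quinone.
- Fallback: it sets out from 15 and comes back at 17, and it reverses the order of the last two steps. Acidolysis of 15 (CF3CO2H, CH2Cl2, with a silane scavenger, harmless at this stage) should give 3-acetoxy-2,5-bis(4-hydroxyphenyl)phenol F6, in which the acetate is still an ordinary aryl ester. Aerobic oxidation with Co(salen) and O2 in MeCN then converts the only phenol with a free para position into the quinone 17. The price is that this oxidation must discriminate between three phenols.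

**Step 3.**
- Main risk: aldol self-condensation of 4 before methylenation, aminolysis of the carbonate by the amine catalyst, and oligomerisation of the product on standing.
- Fallback: it sets out from 9 and comes back at 5, avoiding both the arylacetaldehyde and any amine. Negishi coupling of 9 with isopropenylzinc chloride (from CH2=C(CH3)MgBr and ZnCl2; Pd(PPh3)4, THF, rt) should give tert-butyl 4-(prop-1-en-2-yl)phenyl carbonate F7. Riley oxidation of its allylic methyl group (SeO2, dioxane, 80 °C, finished with MnO2 if the reaction stops at the alcohol level) leads to 5.

**Step 4.**
- Main risk: attack of the Grignard reagent on a carbonate, or transfer of a carbonate group to the magnesium alkoxide on warming.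
- Fallback: it sets out from 9, meets 5 and comes back at 10, so that steps 4 and 6 are both replaced by a softer, more convergent addition. Sonogashira coupling of 9 with ethynyltrimethylsilane (PdCl2(PPh3)2, CuI, Et3N, rt) gives tert-butyl 4-[(trimethylsilyl)ethynyl]phenyl carbonate F8. Buffered desilylation (nBu4NF, AcOH, THF, 0 °C) gives tert-butyl 4-ethynylphenyl carbonate F9. The zinc acetylide made from F9 with Me2Zn in toluene adds to aldehyde 5 at rt to give 10, since organozinc species leave carbonates alone.

## Further compounds

F1 | step 8 | tert-butyl 4-(tributylstannyl)phenyl carbonate | CCCC[Sn](CCCC)(CCCC)c1ccc(OC(=O)OC(C)(C)C)cc1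
F2 | step 8 | 5-bromobenzene-1,3-diol (purchased) | Oc1cc(Br)cc(O)c1
F3 | step 8 | 5-bromo-2-iodobenzene-1,3-diol | Oc1cc(Br)cc(O)c1I
F4 | step 8 | 2,5-bis[4-(tert-butoxycarbonyloxy)phenyl]benzene-1,3-diol | Oc1cc(-c2ccc(OC(=O)OC(C)(C)C)cc2)cc(O)c1-c1ccc(OC(=O)OC(C)(C)C)cc1
F5 | step 9 | 2-hydroxy-3,6-bis[4-(tert-butoxycarbonyloxy)phenyl]-1,4-benzoquinone | OC1=C(c2ccc(OC(=O)OC(C)(C)C)cc2)C(=O)C=C(c2ccc(OC(=O)OC(C)(C)C)cc2)C1=O
F6 | step 10 | 3-acetoxy-2,5-bis(4-hydroxyphenyl)phenol | CC(=O)Oc1cc(-c2ccc(O)cc2)cc(O)c1-c1ccc(O)cc1
F7 | step 3 | tert-butyl 4-(prop-1-en-2-yl)phenyl carbonate | CC(=C)c1ccc(OC(=O)OC(C)(C)C)cc1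
F8 | step 4 | tert-butyl 4-[(trimethylsilyl)ethynyl]phenyl carbonate | C[Si](C)(C)C#Cc1ccc(OC(=O)OC(C)(C)C)cc1
F9 | step 4 | tert-butyl 4-ethynylphenyl carbonate | C#Cc1ccc(OC(=O)OC(C)(C)C)cc1
A1 | alternative 1 | methyl 3-(4-benzyloxyphenyl)-2-oxopropanoate | COC(=O)C(=O)Cc1ccc(OCc2ccccc2)cc1
A2 | alternative 1 | atromentin dibenzyl ether | O=C1C(O)=C(c2ccc(OCc3ccccc3)cc2)C(=O)C(O)=C1c1ccc(OCc2ccccc2)cc1
A3 | alternative 2 | diisopropyl squarate | CC(C)OC1=C(OC(C)C)C(=O)C1=O
A4 | alternative 2 | 3-(4-benzyloxyphenyl)-4-isopropoxycyclobut-3-ene-1,2-dione | CC(C)OC1=C(c2ccc(OCc3ccccc3)cc2)C(=O)C1=O
A5 | alternative 2 | 1-benzyloxy-4-ethynylbenzene | C#Cc1ccc(OCc2ccccc2)cc1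
A6 | alternative 2 | maleoyl metallacycle CoCl(PPh3)2[C(O)C(OiPr)=C(Ar)C(O)], Ar = 4-benzyloxyphenyl (dative P–Co bonds drawn charge-separated) | CC(C)OC1=C(c2ccc(OCc3ccccc3)cc2)C(=O)[Co-2](Cl)([P+](c2ccccc2)(c2ccccc2)c2ccccc2)([P+](c2ccccc2)(c2ccccc2)c2ccccc2)C1=O
A7 | alternative 2 | 3,6-bis(4-benzyloxyphenyl)-2-isopropoxy-1,4-benzoquinone | CC(C)OC1=C(c2ccc(OCc3ccccc3)cc2)C(=O)C=C(c2ccc(OCc3ccccc3)cc2)C1=O
A8 | alternative 3 | rac-4-hydroxy-3-isopropoxy-2-[4-(methoxymethoxy)phenyl]-4-{1-[4-(methoxymethoxy)phenyl]vinyl}cyclobut-2-en-1-one | CC(C)OC1=C(c2ccc(OCOC)cc2)C(=O)C1(O)C(=C)c1ccc(OCOC)cc1
A9 | alternative 3 | 4-hydroxy-3-isopropoxy-2,5-bis[4-(methoxymethoxy)phenyl]hexa-1,3,5-trien-1-one (dienylketene, ketene-bearing carbon and vinyl group cis) | O=C=C(c1ccc(OCOC)cc1)/C(OC(C)C)=C(\C(=C)c1ccc(OCOC)cc1)O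
A10 | alternative 3 | 2,5-bis[4-(methoxymethoxy)phenyl]-3-isopropoxybenzene-1,4-diol | Oc1cc(-c2ccc(OCOC)cc2)c(O)c(OC(C)C)c1-c1ccc(OCOC)cc1
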